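(All runs come from a simulation from invented constants; scatter was added.)

The reading at 80 min is the point of interest: has target outgrown the solution in this flask by then?

| flask | starting material | partner A | partner B | remark | time |
|---|---|---|---|---|---|
| midnight | 48 mM | 1 equiv | 1.3 equiv | run made earlier |  |
| summer | 75 mM | 1 equiv | 1.3 equiv | run made earlier |  |
| flask | 34 mM | 1.00 equiv | 1.30 equiv |  | 80 min |

| run | time / min | target / % | crystals / % |
|---|---|---|---|
| midnight | 8.00 | 0 | 0 |
| midnight | 12.0 | 0.5 | 0 |
| midnight | 20.0 | 2.8 | 0 |
| midnight | 40.0 | 3.5 | 0 |
| midnight | 60.0 | 7.8 | 2.1 |
| midnight | 90.0 | 10.9 | 5.3 |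
| summer | 6.00 | 2.0 | 0.4 |
| summer | 20.0 | 4.6 | 1.3 |
| summer | 30.0 | 6.6 | 2.6 |
| summer | 50.0 | 9.4 | 5.4 |
| summer | 80.0 | 12.5 | 8.4 |
| summer | 90.0 | 14.2 | 10.1 |

(readings scatter by 1 percentage point)

- the target and crystals together standing at 80 min, as a percentage of the starting material charged
- concentration of target in solution at 80 min, in percent of saturation

- target is meant together with its crystals
- solid, in amounts per volume of the solution: crystals

Target in the tables includes its crystals, so the difference of the two columns is dissolved target. At the last reading this is 2.69 mM in the midnight run and 3.07 mM in the summer run. Over the later readings of both runs crystals keep growing while the difference stays level, so it reads as saturation (the solubility limit), on average 2.88 mM. Divided by the charge of this flask, that gives 8.47%, the saturation share: the total, in percent of the starting material charged, past which, on this reading, crystals can begin.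

Now the total. At 80 min the midnight run interpolates to 9.87% and the summer run reads 12.5%, so between these two runs the total reads as growing with the charge to the power 0.530. Carried down to this flask, that gives 8.22%, which is 97.0% of the share, just short of the crossing.

The weak link is saturation. A scatter of 1 percentage point weighs fewer mM in the midnight run, whose charge is smaller. On that run alone the share becomes 7.91%, and the total stands at 104% of it. This reckoning therefore commits to 8.22%, with the solution close to saturation and crystals a trace or none.

The forecast, slightly higher, says 8.5% (6.6% to 10.4%) and 97% of saturation (79% to 112%): “Little or no crystal would have formed”.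

The flask gives 6.88% and 97.4% of saturation, both inside the forecast's ranges.

    2 open intermediate → homo product (k = 0.00885 M⁻¹ s⁻¹)
    open intermediate + second intermediate → target (k = 0.00606 M⁻¹ s⁻¹)
    partner B + partner A → second intermediate (k = 0.00522 M⁻¹ s⁻¹)
    crystals ⇌ target, rate k4*(cs4 - [target]) while solid is left; crystals form when [target] > cs4 (solubility = 2.40 mM, k = 0.00917 s⁻¹)
    starting material + partner B → open intermediate (k = 0.0319 M⁻¹ s⁻¹)

The flask's total stays under its share, crystals stand at 0%, and the solubility limit leaves the total unchanged. The wearing away of partner B and the length of the run, acting together, are part of what holds the total down: without that wearing away the flask reaches 13.9%, and left to 800 min it reaches 19.4%. In a neighbour flask at 85 mM of starting material, equivalents and time held, the share shrinks to 3.39%, so that neighbour's total of 13.1% should leave 9.74% as crystals, and it holds 10.2%.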